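Rings: flavone A (benzo), B (4-hydroxyphenyl), C (pyranone); coumarin D (benzo), E (lactone). The retrosynthesis cuts ring E first (coumarin C4–C4a and O1–C2), then ring C (flavone O1–C8a, C4–C4a, O1–C2), and last the biaryl bond flavone C6–coumarin C8.
Enabling feature: in ring A the ring C oxygen sits on C8a and the ring C carbonyl carbon on the adjacent C4a. Both bonds can therefore be made across a C4a≡C8a aryne, and the oxygen substituent on C5, next to C4a, polarises that aryne so that oxygen goes to C8a and the acyl carbon to C4a.
Forward order: rings A and D are joined by Negishi coupling, and the symmetric biaryl phenol becomes an o-silylaryl triflate. Aryne insertion into 3-(4-methoxyphenyl)propiolic acid with 6-endo-dig closure then builds ring C with ring B attached, ring E is annulated onto ring D, and the methyl ethers fall last.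
Protecting groups: ring D carries MOM ethers and rings A and B carry methyl ethers, so ring D alone has free phenols when ring E is built.
Stereochemistry: the target has no stereocentre, and the hindered biaryl axis is not controlled.

Key step: step 8

Assumption: the target is drawn without stereodescriptors, so the biaryl axis flanked by four oxygen substituents, which becomes stereogenic only in step 10, is taken as racemic.

Step 1
Reactants: 1 3,5-dimethoxyphenol
Product: 2 (3,5-dimethoxyphenoxy)tri(propan-2-yl)silane
Conditions: TIPSCl, imidazole, DMF, rt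
Reagents that add atoms: triisopropylsilyl chloride (TIPSCl), CC(C)[Si](Cl)(C(C)C)C(C)C
Why: Imidazole-promoted O-silylation of a phenol is routine, and the bulky TIPS ether removes the acidic proton, resists n-BuLi and shields its own ortho positions in the metalation that follows.

Step 2
Reactants: 2 (3,5-dimethoxyphenoxy)tri(propan-2-yl)silane
Product: 4 (4-iodo-3,5-dimethoxyphenoxy)tri(propan-2-yl)silane, via ring A aryllithium 3 (not isolated)
Conditions: n-BuLi, THF, 0 °C → rt; then I2, −78 °C → rt
Reagents that add atoms: iodine, [I][I]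
Why: Directed ortho-metalation: the two methoxy groups act together to place lithium on the carbon between them while the hindered, poorly coordinating silyloxy group does not direct, so iodinolysis of 3 puts the halide para to the protected phenol, a position that electrophilic iodination would not reach cleanly.

Step 3
Reactants: 5 resorcinol
Product: 6 1,3-bis(methoxymethoxy)benzene
Conditions: NaH, MOMCl, DMF, 0 °C → rt
Reagents that add atoms: chloromethyl methyl ether (MOMCl), COCCl
Why: Double O-alkylation of resorcinol with MOMCl is standard, and the acetal ethers are strong metalation directors that survive organolithiums, fluoride and heat yet leave under mild acid that does not touch methyl ethers.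

Step 4
Reactants: 6 1,3-bis(methoxymethoxy)benzene; 4 (4-iodo-3,5-dimethoxyphenoxy)tri(propan-2-yl)silane
Product: 9 {4-[2,6-bis(methoxymethoxy)phenyl]-3,5-dimethoxyphenoxy}tri(propan-2-yl)silane, via ring D aryllithium 7 (not isolated), via ring D arylzinc chloride 8 (not isolated)
Conditions: 6, n-BuLi, THF, 0 °C → rt; ZnCl2, THF, 0 °C → rt; then 4, Pd2(dba)3 (cat.), RuPhos, THF, 70 °C
Reagents that add atoms: none
Why: Directed ortho-metalation between the two OMOM groups, transmetalation to zinc and Negishi cross-coupling, a combination that with zerovalent palladium and a bulky dialkylbiarylphosphine is established for tetra-ortho-substituted biaryls and avoids the protodeboronation typical of 2,6-dialkoxyarylboronic acids.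

Step 5
Reactants: 9 {4-[2,6-bis(methoxymethoxy)phenyl]-3,5-dimethoxyphenoxy}tri(propan-2-yl)silane
Product: 10 4-[2,6-bis(methoxymethoxy)phenyl]-3,5-dimethoxyphenol
Conditions: TBAF, AcOH, THF, 0 °C → rt
Reagents that add atoms: none
Why: Fluoride-induced cleavage of the aryl silyl ether, buffered with acetic acid so that the electron-rich phenoxide is not left exposed, leaves MOM and methyl ethers untouched and gives a phenol whose two ortho positions are equivalent.

Step 6
Reactants: 10 4-[2,6-bis(methoxymethoxy)phenyl]-3,5-dimethoxyphenol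
Product: 11 2-bromo-4-[2,6-bis(methoxymethoxy)phenyl]-3,5-dimethoxyphenol
Conditions: NBS (1 equiv), CH2Cl2, −78 °C → 0 °C
Reagents that add atoms: N-bromosuccinimide (NBS), O=C1CCC(=O)N1Br
Why: Electrophilic aromatic bromination: the free phenol ring, activated by three oxygen donors and blocked para, is far more nucleophilic than ring D, its two open positions are equivalent, and one equivalent of NBS at low temperature should stop at the monobromide.

Step 7
Reactants: 11 2-bromo-4-[2,6-bis(methoxymethoxy)phenyl]-3,5-dimethoxyphenol
Product: 15 4-[2,6-bis(methoxymethoxy)phenyl]-3,5-dimethoxy-2-(trimethylsilyl)phenyl trifluoromethanesulfonate, via O-trimethylsilyl ether 12 (not isolated), via C2 aryllithium 13 (not isolated), via lithium silylphenoxide 14 (not isolated)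
Conditions: HMDS, THF, 70 °C, then evaporation; n-BuLi, THF, −78 °C; then Tf2O, −78 °C → 0 °C
Reagents that add atoms: hexamethyldisilazane (HMDS), C[Si](C)(C)N[Si](C)(C)C; trifluoromethanesulfonic anhydride (Tf2O), O=S(=O)(OS(=O)(=O)C(F)(F)F)C(F)(F)F
Why: This is the standard passage from an o-bromophenol to an o-silylaryl triflate: O-silylation, bromine–lithium exchange (faster at −78 °C than any metalation directed by OMOM), retro-Brook 1,3-shift of silicon from oxygen to the carbanion (13 to 14) and O-triflation of the lithium phenoxide.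

Step 8
Reactants: 15 4-[2,6-bis(methoxymethoxy)phenyl]-3,5-dimethoxy-2-(trimethylsilyl)phenyl trifluoromethanesulfonate; 16 3-(4-methoxyphenyl)propiolic acid
Product: 20 6-[2,6-bis(methoxymethoxy)phenyl]-5,7-dimethoxy-2-(4-methoxyphenyl)-4H-chromen-4-one, via aryne 17 (not isolated), via aryl anion 18 (not isolated), via hydroxyaryl ynone 19 (not isolated)
Conditions: CsF (4 equiv), THF, 125 °C (sealed tube)
Reagents that add atoms: none
Why: Fluoride attacks silicon of 15 and triflate departs to give aryne 17, the caesium carboxylate of 16 adds through oxygen to C8a (flavone numbering), and the aryl anion 18 thus placed on C4a attacks the adjacent ester carbonyl through a four-membered transition state and collapses to the phenoxide of ynone 19, which amounts to insertion of the aryne into the acid C–O bond (C8a–O1 and C4a–C4 made). The closest known reaction type is this very fluoride-induced insertion of arynes from o-silylaryl triflates into carboxylic acids in hot THF, which with arylpropiolic acids is known to run on to flavones. Ring C closes by 6-endo-dig oxa-Michael addition of the C8a phenoxide to the alkyne carbon that bears the anisyl group (O1–C2), the C3 carbanion recovers the proton parked as bifluoride, and the aprotic medium favours this mode over 5-exo-dig closure to an aurone. The selectivity needed is attack of oxygen at C8a and not C4a: the C5 methoxy group beside C4a bends the aryne so that C8a is the more linear, more electrophilic and less crowded terminus and stabilises by induction the charge that builds up on C4a, whereas the distant C7 methoxy group and the C6 aryl group weigh little. Acyl transfer must also outrun protonation of 18, for which excess CsF (acid held as carboxylate), the slow release of aryne by sparingly soluble CsF and the high temperature are chosen. No stereocentre is created, and since both ortho positions of phenol 10 were equivalent the aryl group can end up only on C6.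

Step 9
Reactants: 20 6-[2,6-bis(methoxymethoxy)phenyl]-5,7-dimethoxy-2-(4-methoxyphenyl)-4H-chromen-4-one
Product: 21 6-(2,6-dihydroxyphenyl)-5,7-dimethoxy-2-(4-methoxyphenyl)-4H-chromen-4-one
Conditions: conc. HCl (cat.), MeOH, 50 °C
Reagents that add atoms: none
Why: Acid-catalysed acetal exchange removes both MOM groups, methanol traps the formaldehyde unit so that it cannot alkylate the liberated resorcinol, and aryl methyl ethers and the flavone core are inert to these conditions.

Step 10
Reactants: 21 6-(2,6-dihydroxyphenyl)-5,7-dimethoxy-2-(4-methoxyphenyl)-4H-chromen-4-one; 22 ethyl propiolate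
Product: 23 6-(7-hydroxy-2-oxo-2H-chromen-8-yl)-5,7-dimethoxy-2-(4-methoxyphenyl)-4H-chromen-4-one
Conditions: ZnCl2, 1,4-dioxane, 100 °C
Reagents that add atoms: none
Why: Pechmann-type coumarin synthesis with a propiolate ester, known for resorcinol and its 2-substituted derivatives: ZnCl2 promotes C-alkenylation of ring D para to one hydroxyl and the hydroxyl ortho to the new bond lactonises, and because ring D is the only ring with free phenols, its two reactive positions are equivalent and ring A is capped and deactivated by the Lewis-acid-bound C4 carbonyl, a single 7-hydroxy-8-arylcoumarin should arise.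

Step 11
Reactants: 23 6-(7-hydroxy-2-oxo-2H-chromen-8-yl)-5,7-dimethoxy-2-(4-methoxyphenyl)-4H-chromen-4-one
Product: 24 5,7-dihydroxy-6-(7-hydroxy-2-oxo-2H-chromen-8-yl)-2-(4-hydroxyphenyl)-4H-chromen-4-one (CNP0223343.0)
Conditions: BBr3 (excess), CH2Cl2, −78 °C → rt; then H2O
Reagents that add atoms: none
Why: Lewis-acid cleavage of aryl methyl ethers with BBr3 is routine for methoxyflavones and methoxycoumarins, the lactone re-closes on aqueous work-up should it open, and the low temperature avoids the Wessely–Moser ring-opening isomerisation (6-aryl to 8-aryl flavone) that hot mineral acid could trigger.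

Compound list
1 | 3,5-dimethoxyphenol | COc1cc(O)cc(OC)c1 | starting material
2 | (3,5-dimethoxyphenoxy)tri(propan-2-yl)silane | COc1cc(OC)cc(O[Si](C(C)C)(C(C)C)C(C)C)c1 | intermediate
3 | [2,6-dimethoxy-4-(triisopropylsilyloxy)phenyl]lithium | [Li]c1c(OC)cc(O[Si](C(C)C)(C(C)C)C(C)C)cc1OC | intermediate
4 | (4-iodo-3,5-dimethoxyphenoxy)tri(propan-2-yl)silane | COc1cc(O[Si](C(C)C)(C(C)C)C(C)C)cc(OC)c1I | intermediate
5 | resorcinol | Oc1cccc(O)c1 | starting material
6 | 1,3-bis(methoxymethoxy)benzene | COCOc1cccc(OCOC)c1 | intermediate
7 | [2,6-bis(methoxymethoxy)phenyl]lithium | [Li]c1c(OCOC)cccc1OCOC | intermediate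
8 | [2,6-bis(methoxymethoxy)phenyl]zinc chloride | Cl[Zn]c1c(OCOC)cccc1OCOC | intermediate
9 | {4-[2,6-bis(methoxymethoxy)phenyl]-3,5-dimethoxyphenoxy}tri(propan-2-yl)silane | COCOc1cccc(OCOC)c1-c1c(OC)cc(O[Si](C(C)C)(C(C)C)C(C)C)cc1OC | intermediate
10 | 4-[2,6-bis(methoxymethoxy)phenyl]-3,5-dimethoxyphenol | COCOc1cccc(OCOC)c1-c1c(OC)cc(O)cc1OC | intermediate
11 | 2-bromo-4-[2,6-bis(methoxymethoxy)phenyl]-3,5-dimethoxyphenol | COCOc1cccc(OCOC)c1-c1c(OC)cc(O)c(Br)c1OC | intermediate
12 | {2-bromo-4-[2,6-bis(methoxymethoxy)phenyl]-3,5-dimethoxyphenoxy}trimethylsilane | COCOc1cccc(OCOC)c1-c1c(OC)cc(O[Si](C)(C)C)c(Br)c1OC | intermediate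
13 | {3-[2,6-bis(methoxymethoxy)phenyl]-2,4-dimethoxy-6-(trimethylsilyloxy)phenyl}lithium | COCOc1cccc(OCOC)c1-c1c(OC)cc(O[Si](C)(C)C)c([Li])c1OC | intermediate
14 | lithium 4-[2,6-bis(methoxymethoxy)phenyl]-3,5-dimethoxy-2-(trimethylsilyl)phenoxide | [Li+].COCOc1cccc(OCOC)c1-c1c(OC)cc([O-])c([Si](C)(C)C)c1OC | intermediate
15 | 4-[2,6-bis(methoxymethoxy)phenyl]-3,5-dimethoxy-2-(trimethylsilyl)phenyl trifluoromethanesulfonate | COCOc1cccc(OCOC)c1-c1c(OC)cc(OS(=O)(=O)C(F)(F)F)c([Si](C)(C)C)c1OC | intermediate
16 | 3-(4-methoxyphenyl)propiolic acid | COc1ccc(cc1)C#CC(=O)O | starting material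
17 | 4-[2,6-bis(methoxymethoxy)phenyl]-3,5-dimethoxybenzyne (triple bond between the former C1 and C2 of 15) | COCOc1cccc(OCOC)c1C1=C(OC)C#CC=C1OC | intermediate
18 | 5-[2,6-bis(methoxymethoxy)phenyl]-4,6-dimethoxy-2-{[3-(4-methoxyphenyl)prop-2-ynoyl]oxy}phenylcaesium | [Cs+].COc1ccc(cc1)C#CC(=O)Oc1cc(OC)c(-c2c(OCOC)cccc2OCOC)c(OC)[c-]1 | intermediate
19 | 1-{3-[2,6-bis(methoxymethoxy)phenyl]-6-hydroxy-2,4-dimethoxyphenyl}-3-(4-methoxyphenyl)prop-2-yn-1-one (present in step 8 as its caesium phenoxide) | COc1ccc(cc1)C#CC(=O)c1c(O)cc(OC)c(-c2c(OCOC)cccc2OCOC)c1OC | intermediate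
20 | 6-[2,6-bis(methoxymethoxy)phenyl]-5,7-dimethoxy-2-(4-methoxyphenyl)-4H-chromen-4-one | COc1ccc(cc1)-c1cc(=O)c2c(OC)c(-c3c(OCOC)cccc3OCOC)c(OC)cc2o1 | intermediate
21 | 6-(2,6-dihydroxyphenyl)-5,7-dimethoxy-2-(4-methoxyphenyl)-4H-chromen-4-one | COc1ccc(cc1)-c1cc(=O)c2c(OC)c(-c3c(O)cccc3O)c(OC)cc2o1 | intermediate
22 | ethyl propiolate | C#CC(=O)OCC | starting material
23 | 6-(7-hydroxy-2-oxo-2H-chromen-8-yl)-5,7-dimethoxy-2-(4-methoxyphenyl)-4H-chromen-4-one | COc1ccc(cc1)-c1cc(=O)c2c(OC)c(-c3c(O)ccc4ccc(=O)oc34)c(OC)cc2o1 | intermediate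
24 | 5,7-dihydroxy-6-(7-hydroxy-2-oxo-2H-chromen-8-yl)-2-(4-hydroxyphenyl)-4H-chromen-4-one | O=c1ccc2ccc(O)c(-c3c(O)cc4oc(-c5ccc(O)cc5)cc(=O)c4c3O)c2o1 | target

Total step count: 11. Longest linear sequence: 10 (steps 1, 2 and 4 to 11, from 3,5-dimethoxyphenol).

Steps most likely to fail

Step 8 is the most exposed.
- What may go wrong: the aryl anion may be protonated ahead of the acyl shift (plain O-arylation). The propiolate may also decarboxylate thermally, or closure may go 5-exo-dig instead of 6-endo-dig.
- The fallback leaves aryne chemistry. It sets out from phenol 10 and reaches the same ynone by carbonyl addition.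
- Magnesium-mediated ortho-formylation (MgCl2, Et3N, paraformaldehyde, MeCN, reflux) should give 3-[2,6-bis(methoxymethoxy)phenyl]-6-hydroxy-2,4-dimethoxybenzaldehyde F1.
- Two equivalents of lithium (4-methoxyphenyl)acetylide (from 4-ethynylanisole and n-BuLi, THF, −78 °C) should then give racemic 1-{3-[2,6-bis(methoxymethoxy)phenyl]-6-hydroxy-2,4-dimethoxyphenyl}-3-(4-methoxyphenyl)prop-2-yn-1-ol F2.
- MnO2 in CH2Cl2 should oxidise this alcohol to ynone 19, which K2CO3 in acetone closes to 20, where the route is rejoined.

Step 4 comes next.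
- What may go wrong: transmetalation and reductive elimination at a palladium centre that carries two 2,6-dialkoxyaryl groups may be slow. That leaves time for protodemetalation, reduction of the iodide and homocoupling.
- The fallback forms the biaryl bond without a transition metal and without the iodide. It sets out from 6.
- Compound 6 is lithiated to 7 as before and added at −78 °C in THF to commercial 2,6-dimethoxy-1,4-benzoquinone.
- The carbonyl flanked by the two methoxy-bearing carbons is the more electrophilic one, because the other is a doubly vinylogous ester.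
- 1,2-Addition should therefore give 4-[2,6-bis(methoxymethoxy)phenyl]-4-hydroxy-3,5-dimethoxycyclohexa-2,5-dien-1-one F3.
- Reductive aromatisation of this p-quinol with Zn in AcOH at rt should deliver phenol 10 directly, where the route is rejoined.

Step 10 is third.
- What may go wrong: the flavone carbonyl may sequester the Lewis acid, and the propiolate may polymerise faster than ring D is C-alkenylated. The C5 methyl ether may also be partly lost.
- The fallback sets out from 21 and installs the three carbons of ring E in two separate operations.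
- Vilsmeier–Haack formylation (POCl3, DMF, MeCN, 0 °C → rt, then H2O) is well known for 2-substituted resorcinols. It should give 2,4-dihydroxy-3-[5,7-dimethoxy-2-(4-methoxyphenyl)-4-oxo-4H-chromen-6-yl]benzaldehyde F4.
- Wittig olefination with Ph3P=CHCO2Et in refluxing N,N-diethylaniline should pass through ethyl (E)-3-{2,4-dihydroxy-3-[5,7-dimethoxy-2-(4-methoxyphenyl)-4-oxo-4H-chromen-6-yl]phenyl}prop-2-enoate F5.
- At that temperature this ester isomerises and lactonises to 23, where the route is rejoined.

Further compounds
F1 | step 8 | 3-[2,6-bis(methoxymethoxy)phenyl]-6-hydroxy-2,4-dimethoxybenzaldehyde | COCOc1cccc(OCOC)c1-c1c(OC)cc(O)c(C=O)c1OC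
F2 | step 8 | 1-{3-[2,6-bis(methoxymethoxy)phenyl]-6-hydroxy-2,4-dimethoxyphenyl}-3-(4-methoxyphenyl)prop-2-yn-1-ol (racemic) | COc1ccc(cc1)C#CC(O)c1c(O)cc(OC)c(-c2c(OCOC)cccc2OCOC)c1OC
F3 | step 4 | 4-[2,6-bis(methoxymethoxy)phenyl]-4-hydroxy-3,5-dimethoxycyclohexa-2,5-dien-1-one | COCOc1cccc(OCOC)c1C1(O)C(OC)=CC(=O)C=C1OC
F4 | step 10 | 2,4-dihydroxy-3-[5,7-dimethoxy-2-(4-methoxyphenyl)-4-oxo-4H-chromen-6-yl]benzaldehyde | COc1ccc(cc1)-c1cc(=O)c2c(OC)c(-c3c(O)ccc(C=O)c3O)c(OC)cc2o1
F5 | step 10 | ethyl (E)-3-{2,4-dihydroxy-3-[5,7-dimethoxy-2-(4-methoxyphenyl)-4-oxo-4H-chromen-6-yl]phenyl}prop-2-enoate | CCOC(=O)/C=C/c1ccc(O)c(-c2c(OC)cc3oc(-c4ccc(OC)cc4)cc(=O)c3c2OC)c1O
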